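**Assumptions:** (R)-3-hydroxy-γ-butyrolactone, tigloyl chloride, methyl acrylate and 3-methylfuran are purchased. 2-Bromo-3-methylfuran is made fresh and used crude. NBS brominates 3-methylfuran mainly at C2.

## Retrosynthetic overview
1. The target comes from an intramolecular Cr(II) (Nozaki–Hiyama–Kishi, NHK) allylation that joins C6 and C7. It closes the 10-membered ring and, after lactonisation, the α-methylene-γ-butyrolactone.
2. The C6 aldehyde, its (Z)-β-methyl alkene and the bridged 3(2H)-furanone all arise from one oxidative dearomatisation. The substrate is a 2,3-disubstituted furan (from 3-methylfuran) carrying a tertiary α-ketol; the furanone ring forms at this stage.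
3. C8 comes from (R)-3-hydroxy-γ-butyrolactone. C10 is set by chelation-controlled addition to the β-hydroxy methyl ketone. C7 becomes sp² (via a Morita–Baylis–Hillman adduct and allylic bromide) and is re-set in the NHK step.
4. Ring order: furanone (step 12), then the 10-membered carbocycle and γ-lactone together (step 13).

## Route

**Step 1**
Reactants: 1 (R)-3-hydroxy-γ-butyrolactone
Product: 2 (R)-3,4-dihydroxy-N-methoxy-N-methylbutanamide
Conditions: MeNH(OMe)·HCl, AlMe3, CH2Cl2, 0 °C → rt
Reagents that add atoms: N,O-dimethylhydroxylamine, CNOC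
Why: Weinreb aminolysis of the lactone opens the ring and keeps the C8 centre untouched.

**Step 2**
Reactants: 2
Product: 3 (R)-4-[(tert-butyldiphenylsilyl)oxy]-3-hydroxy-N-methoxy-N-methylbutanamide
Conditions: TBDPSCl, imidazole, CH2Cl2, 0 °C
Reagents that add atoms: TBDPSCl, CC(C)(C)[Si](Cl)(c1ccccc1)c1ccccc1
Why: Silylation is selective for the primary hydroxyl, leaving the secondary C8–OH free to chelate in step 4.

**Step 3**
Reactants: 3
Product: 4 (R)-5-[(tert-butyldiphenylsilyl)oxy]-4-hydroxypentan-2-one
Conditions: MeMgBr (3.5 equiv), THF, 0 °C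
Reagents that add atoms: methylmagnesium bromide, C[Mg]Br
Why: A Weinreb amide gives the methyl ketone (C10 and C14) without over-addition; the first equivalents simply deprotonate the free OH.

**Step 4**
Reactants: 4
Product: 5 (3R,5R)-6-[(tert-butyldiphenylsilyl)oxy]-3,5-dihydroxy-3-methylhexan-2-one
Conditions: (i) 1-ethoxyvinyllithium (from ethyl vinyl ether and t-BuLi), MgBr2·OEt2, THF, −78 °C; (ii) 1 M HCl, THF, rt
Reagents that add atoms: 1-ethoxyvinyllithium, C=C(OCC)[Li]; water, O
Why: This is a chelation-controlled (Cram-chelate) Grignard-type addition to a β-hydroxy ketone.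
- In the six-membered Mg chelate the CH2OTBDPS group sits equatorial. Axial attack syn to the axial H at C8 gives the 1,3-anti diol, which is the required (10R) configuration relative to C8 (R).
- Acid then hydrolyses the enol ether to the C1 methyl ketone.
- Expected dr is roughly 4:1 or better, and the minor diastereomer is removed by chromatography.
- Compound 5 may exist partly as a cyclic hemiketal.

**Step 5**
Reactants: 6 3-methylfuran
Product: 7 2-bromo-3-methylfuran
Conditions: NBS, DMF, 0 °C, dark; used crude
Reagents that add atoms: N-bromosuccinimide, O=C1CCC(=O)N1Br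
Why: Electrophilic bromination occurs at the more reactive C2 position, which is α to O and ortho to the methyl group.

**Step 6**
Reactants: 5 and 7
Product: 8 (3R,5R)-6-[(tert-butyldiphenylsilyl)oxy]-3,5-dihydroxy-3-methyl-1-(3-methylfuran-2-yl)hexan-2-one
Conditions: Pd2(dba)3, XPhos, Cs2CO3, toluene, 80 °C
Reagents that add atoms: none
Why: Pd-catalysed α-heteroarylation of a methyl ketone joins C2 to C3 of the future furan. Only the C1 methyl is enolisable, because C10 is quaternary, so regiochemistry is unambiguous. A mild carbonate base limits α-ketol rearrangement, and no stereocentre is touched.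

**Step 7**
Reactants: 8 and 9 tigloyl chloride ((E)-2-methylbut-2-enoyl chloride)
Product: 10 (2R,4R)-1-[(tert-butyldiphenylsilyl)oxy]-4-hydroxy-4-methyl-5-oxo-6-(3-methylfuran-2-yl)hexan-2-yl (2E)-2-methylbut-2-enoate
Conditions: Et3N, DMAP (cat.), CH2Cl2, 0 °C
Reagents that add atoms: none (the acyl chloride is reactant 9)
Why: Acylation is selective for the secondary C8–OH over the tertiary C10–OH and installs the tiglate with retention.

**Step 8**
Reactants: 10
Product: 11 (2R,4R)-1,4-dihydroxy-4-methyl-5-oxo-6-(3-methylfuran-2-yl)hexan-2-yl (2E)-2-methylbut-2-enoate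
Conditions: TBAF, AcOH (1:1), THF, 0 °C
Reagents that add atoms: none
Why: Buffered desilylation minimises 8→7 acyl migration and base-mediated side reactions.

**Step 9**
Reactants: 11
Product: 12 (2R,4R)-4-hydroxy-4-methyl-1,5-dioxo-6-(3-methylfuran-2-yl)hexan-2-yl (2E)-2-methylbut-2-enoate
Conditions: Dess–Martin periodinane, NaHCO3, CH2Cl2, 0 °C → rt
Reagents that add atoms: none
Why: Mild oxidation of the primary alcohol to the α-acyloxy aldehyde, with no epimerisation expected under buffered conditions. The aldehyde can close onto C10–OH as a lactol, but this re-opens in the next step.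

**Step 10**
Reactants: 12 and 13 methyl acrylate
Product: 14 methyl (4R,6R)-3,6-dihydroxy-6-methyl-2-methylidene-4-[(2E)-2-methylbut-2-enoyloxy]-7-oxo-8-(3-methylfuran-2-yl)octanoate (C3 epimeric mixture)
Conditions: DABCO (0.3 equiv), neat or MeOH, rt
Reagents that add atoms: none (methyl acrylate is reactant 13)
Why: Morita–Baylis–Hillman reaction. The new C7 carbinol stereocentre is irrelevant because it is destroyed in step 11. A competing intramolecular aldol of the C2 methylene onto the aldehyde is possible, so reaction time is kept short.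

**Step 11**
Reactants: 14
Product: 15 methyl (2Z,4R,6R)-2-(bromomethyl)-6-hydroxy-6-methyl-4-[(2E)-2-methylbut-2-enoyloxy]-7-oxo-8-(3-methylfuran-2-yl)oct-2-enoate
Conditions: MsCl, Et3N, CH2Cl2, 0 °C; then LiBr, THF, 0 °C → rt
Reagents that add atoms: lithium bromide, [Li+].[Br-]
Why: Mesylation then SN2′ displacement by bromide, with allylic transposition, gives the (Z)-2-(bromomethyl)alk-2-enoate. Both MBH epimers converge to one sp² C7, and furan-compatible conditions are used (no NBS or HBr).

**Step 12**
Reactants: 15
Product: 16 methyl (2Z,4R)-2-(bromomethyl)-4-[(2E)-2-methylbut-2-enoyloxy]-5-[(2R)-2-methyl-5-[(1Z)-1-methyl-3-oxoprop-1-en-1-yl]-3-oxofuran-2(3H)-yl]pent-2-enoate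
Conditions: DMDO (acetone, 0 °C, 20 min, dark); then PPTS (0.1 equiv), CH2Cl2, rt
Reagents that add atoms: dimethyldioxirane, CC1(C)OO1 (delivers one O)
Why: This is the key dearomatisation (furan oxidative ring opening, of the type that gives cis-enediones).
- DMDO opens the 2,3-disubstituted furan to the cis 4-oxo-enal. The cis geometry fixes the (Z)-β-methyl enal (C3 and C6 cis; C6 and the C15 methyl trans).
- The C3 ketone is trapped by the tertiary C10–OH in a 5-exo hemiketalisation, and dehydration gives the conjugated 3(2H)-furanone. C10 is untouched.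

Proposed new method: this specific oxidation–cyclodehydration cascade has no direct precedent. Its closest known reaction types are furan → cis-2-ene-1,4-dione oxidation, and acid cyclodehydration of α′-hydroxy-1,3-diketones to 3(2H)-furanones. The risks are Z→E isomerisation and an aldol of the transient 1,3-diketone onto the aldehyde, so the cyclisation is acid-triggered immediately to remove the nucleophilic C2 position.

**Step 13**
Reactants: 16
Product: 17 atripliciolide tiglate (target)
Conditions: CrCl2 (10 equiv), NiCl2 (2 mol %), DMF, ~3 mM, syringe-pump addition over 8 h, 25 °C; then TsOH (cat.), CH2Cl2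
Reagents that add atoms: none
Why: Intramolecular NHK allylation. The allylchromium reacts at its γ-carbon (C7) with the C6 aldehyde through a chair transition state, and anti selectivity gives the trans-lactone relationship. The macrocyclic conformation, enforced by the C8 and C10 centres and the bridged furanone, is expected to select (6R,7R). Lactonisation of the alkoxide or hydroxy ester with the C12 methyl ester expels MeOH and delivers the α-methylene-γ-butyrolactone. Chromium chemoselectively attacks the aldehyde, not the furanone, ketone or esters.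

Proposed new method: NHK macrocyclisation onto a pre-formed bridged furanone is unprecedented. The closest known reaction is the Cr-mediated intramolecular allylation used to build germacranolide 10-membered rings, and the cis alkene in the ring favours closure.

## Compound list
1 | (R)-3-hydroxy-γ-butyrolactone | O=C1C[C@@H](O)CO1 | starting material
2 | (R)-3,4-dihydroxy-N-methoxy-N-methylbutanamide | CON(C)C(=O)C[C@@H](O)CO | intermediate
3 | (R)-4-(TBDPSO)-3-hydroxy-N-methoxy-N-methylbutanamide | CON(C)C(=O)C[C@@H](O)CO[Si](c1ccccc1)(c1ccccc1)C(C)(C)C | intermediate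
4 | (R)-5-(TBDPSO)-4-hydroxypentan-2-one | CC(=O)C[C@@H](O)CO[Si](c1ccccc1)(c1ccccc1)C(C)(C)C | intermediate
5 | (3R,5R)-6-(TBDPSO)-3,5-dihydroxy-3-methylhexan-2-one | CC(=O)[C@](C)(O)C[C@@H](O)CO[Si](c1ccccc1)(c1ccccc1)C(C)(C)C | intermediate
6 | 3-methylfuran | Cc1ccoc1 | starting material
7 | 2-bromo-3-methylfuran | Cc1ccoc1Br | intermediate
8 | (3R,5R)-6-(TBDPSO)-3,5-dihydroxy-3-methyl-1-(3-methylfuran-2-yl)hexan-2-one | Cc1ccoc1CC(=O)[C@](C)(O)C[C@@H](O)CO[Si](c2ccccc2)(c2ccccc2)C(C)(C)C | intermediate
9 | tigloyl chloride | ClC(=O)/C(C)=C/C | starting material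
10 | tiglate of 8 at the C5-OH (2R,4R) | Cc1ccoc1CC(=O)[C@](C)(O)C[C@@H](OC(=O)/C(C)=C/C)CO[Si](c2ccccc2)(c2ccccc2)C(C)(C)C | intermediate
11 | primary alcohol (2R,4R) | Cc1ccoc1CC(=O)[C@](C)(O)C[C@@H](OC(=O)/C(C)=C/C)CO | intermediate
12 | α-tigloyloxy aldehyde (2R,4R) | Cc1ccoc1CC(=O)[C@](C)(O)C[C@@H](OC(=O)/C(C)=C/C)C=O | intermediate
13 | methyl acrylate | C=CC(=O)OC | starting material
14 | MBH adduct (4R,6R; C3 epimeric) | Cc1ccoc1CC(=O)[C@](C)(O)C[C@@H](OC(=O)/C(C)=C/C)C(O)C(=C)C(=O)OC | intermediate
15 | (Z)-allylic bromide (2Z,4R,6R) | Cc1ccoc1CC(=O)[C@](C)(O)C[C@@H](OC(=O)/C(C)=C/C)/C=C(\CBr)C(=O)OC | intermediate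
16 | furanone Z-enal allylic bromide | O=C/C=C(/C)C1=CC(=O)[C@@](C)(C[C@@H](OC(=O)/C(C)=C/C)/C=C(\CBr)C(=O)OC)O1 | intermediate
17 | atripliciolide tiglate (6R,7R,8R,10R) | C=C1C(=O)O[C@@H]2/C=C(/C)C3=CC(=O)[C@@](C)(C[C@@H](OC(=O)/C(C)=C/C)[C@@H]12)O3 | target

## Totals
Total steps: 13. Longest linear sequence: 12 (1 → 2 → 3 → 4 → 5 → 8 → 10 → 11 → 12 → 14 → 15 → 16 → 17; step 5 runs in parallel).

## Three steps most likely to fail
1. **Step 13 (macro-NHK onto the bridged furanone; strain and C6/C7 stereocontrol).**
   - Fallback: pre-form the trans-α-methylene lactone by intermolecular Cr-mediated allylation of acrolein with the allylic bromide.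
   - Then close the ring by RCM between a 5-isopropenyl-3(2H)-furanone and the resulting vinyl carbinol, which forms the C4=C5 trisubstituted alkene in the 9-membered ring.
2. **Step 12 (dearomative cascade; Z→E isomerisation or aldol of the transient diketone).**
   - Fallback: drop the dearomatisation. Claisen-condense the methyl ketone of 5 (after arylation is omitted) with methyl (Z)-4,4-dimethoxy-2-methylbut-2-enoate.
   - Then effect acid cyclodehydration to the 5-alkenyl furanone and acetal hydrolysis to give the Z-enal.
3. **Step 6 (α-heteroarylation with unstable 2-bromo-3-methylfuran in the presence of free OH/α-ketol groups).**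
   - Fallback: add vinylMgBr in step 4 instead of the ethoxyvinyl reagent.
   - Then do a VO(acac)2/TBHP epoxidation and open the epoxide at its terminal carbon with 2-lithio-3-methylfuran.
   - Finally oxidise the C1 secondary alcohol with Dess–Martin periodinane.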